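**Strategy.** The cyclopentene (C1 bears CH2OAc, C2 the formyl group, C3 the side chain) is built by a [3+2] annulation that exploits the C4H2–C5H2 ethano edge flanking the tetrasubstituted C1=C2 double bond. Ring atoms C2, C3 and C4 arrive as an enantiopure 1-(ethoxycarbonyl)cyclopropylphosphonium salt carrying the complete side chain; C1, C5 and the oxygenated exocyclic carbon come from the kinetic enolate of silyl-protected hydroxyacetone. In one operation the enolate opens the cyclopropane at its CH2 (C4–C5 bond) and the released ester-stabilised ylide closes on the ketone by intramolecular Wittig olefination (C1=C2 bond). The C3/side-chain stereodiad is set earlier by a proline-catalysed anti cross-aldol and a stereoinvertive cyclopropane closure.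

Key step: step 7

Remark: compounds 2, 5, 10 and 12 are treated as purchasable.
Remark: the configuration at C1 of cyclopropane 11 is assumed (phosphorus trans to the C2 substituent); it has no consequence because this centre is erased in step 7.

Step 1
Reactants: 1 geranyl bromide [(2E)-1-bromo-3,7-dimethylocta-2,6-diene]; 2 [2-(1,3-dioxan-2-yl)ethyl]magnesium bromide
Product: 3 2-[(4E)-5,9-dimethyldeca-4,8-dien-1-yl]-1,3-dioxane
Conditions: Li2CuCl4 (3 mol%), THF, −20 → 0 °C
Reagents that add atoms: none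
Why: Li2CuCl4-catalysed cross-coupling of a primary alkyl Grignard reagent with an allylic bromide should substitute at the primary allylic carbon with retention of the E double bond.

Step 2
Reactants: 3 2-[(4E)-5,9-dimethyldeca-4,8-dien-1-yl]-1,3-dioxane
Product: 4 (5E)-6,10-dimethylundeca-5,9-dienal
Conditions: 1 M HCl, THF, 50 °C
Reagents that add atoms: water, O
Why: Acid-catalysed acetal hydrolysis frees the aldehyde, and dilute acid at moderate temperature should leave the trisubstituted alkenes untouched.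

Step 3
Reactants: 4 (5E)-6,10-dimethylundeca-5,9-dienal; 5 2-[(triisopropylsilyl)oxy]acetaldehyde
Product: 7 (2R,3S,6E)-3-(dimethoxymethyl)-7,11-dimethyl-1-[(triisopropylsilyl)oxy]dodeca-6,10-dien-2-ol, via aldol 6 (not isolated)
Conditions: L-proline (15 mol%), DMF, 4 °C, slow addition of 4 to 5 (2 equiv); then HC(OMe)3, camphorsulfonic acid (30 mol%), 23 °C
Reagents that add atoms: trimethyl orthoformate, COC(OC)OC
Why: Proline-catalysed direct cross-aldol reaction (enamine catalysis): the anti enamine of 4 should add to the more electrophilic α-silyloxy aldehyde 5 through the hydrogen-bonded chair-like transition state, setting the 2,3-anti (2S,3R) pair under catalyst control, and the labile β-hydroxy aldehyde is trapped in the flask as its dimethyl acetal.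

Step 4
Reactants: 7 (2R,3S,6E)-3-(dimethoxymethyl)-7,11-dimethyl-1-[(triisopropylsilyl)oxy]dodeca-6,10-dien-2-ol
Product: 8 (2R,3S,6E)-3-(dimethoxymethyl)-7,11-dimethyldodeca-6,10-diene-1,2-diol
Conditions: Bu4NF, THF, 0 → 23 °C
Reagents that add atoms: none
Why: Fluoride-mediated silyl ether cleavage under basic conditions leaves the dimethyl acetal and both stereocentres untouched.

Step 5
Reactants: 8 (2R,3S,6E)-3-(dimethoxymethyl)-7,11-dimethyldodeca-6,10-diene-1,2-diol
Product: 9 (4R)-4-[(2S,5E)-1,1-dimethoxy-6,10-dimethylundeca-5,9-dien-2-yl]-1,3,2-dioxathiolane 2,2-dioxide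
Conditions: NaH (2.2 equiv), THF, −40 °C; then 1,1′-sulfonyldiimidazole, −40 → 0 °C
Reagents that add atoms: 1,1′-sulfonyldiimidazole, O=S(=O)(n1ccnc1)n1ccnc1
Why: Double O-sulfonylation by sulfonyl transfer closes the five-membered cyclic sulfate without an oxidant, so the trisubstituted alkenes are spared and neither stereocentre is touched.

Step 6
Reactants: 9 (4R)-4-[(2S,5E)-1,1-dimethoxy-6,10-dimethylundeca-5,9-dien-2-yl]-1,3,2-dioxathiolane 2,2-dioxide; 10 ethyl (triphenyl-λ5-phosphanylidene)acetate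
Product: 11 [(1S,2R)-2-[(2S,5E)-1,1-dimethoxy-6,10-dimethylundeca-5,9-dien-2-yl]-1-(ethoxycarbonyl)cyclopropyl]triphenylphosphonium tetrafluoroborate
Conditions: 10 (2.1 equiv), MeCN, 23 → 70 °C; then aq. NaBF4, CH2Cl2
Reagents that add atoms: sodium tetrafluoroborate, [Na+].F[B-](F)(F)F
Why: Proposed new method: the ester-stabilised ylide should C-alkylate at the primary carbon of the cyclic sulfate, the second equivalent regenerates the ylide by transylidation, and 3-exo-tet displacement of the secondary sulfate monoester with inversion closes the ring and sets the (2R) cyclopropane carbon; the closest known reaction types are the C-alkylation of stabilised phosphorus ylides with alkyl halides and the cyclopropanation of malonate or phosphonoacetate anions with 1,2-cyclic sulfates.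

Step 7
Reactants: 11 [(1S,2R)-2-[(2S,5E)-1,1-dimethoxy-6,10-dimethylundeca-5,9-dien-2-yl]-1-(ethoxycarbonyl)cyclopropyl]triphenylphosphonium tetrafluoroborate; 12 1-[(tert-butyldimethylsilyl)oxy]propan-2-one
Product: 16 (6R)-6-[(2S,5E)-1,1-dimethoxy-6,10-dimethylundeca-5,9-dien-2-yl]-3,4,5,6-tetrahydro-1H-cyclopenta[c]furan-1-one, via lithium enolate 13 (not isolated), via keto ylide 14 (not isolated), via cyclopentene ester 15 (not isolated)
Conditions: 12, LiN(iPr)2 (1.05 equiv), THF, −78 °C; then 11, THF/DMPU, −78 → 23 °C, then 65 °C; then Bu4NF, 23 °C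
Reagents that add atoms: none
Why: The methyl-side lithium enolate 13 attacks the unsubstituted CH2 of the doubly activated cyclopropane in an SN2 ring opening (homoconjugate addition) that makes the C4–C5 bond and releases the ester-stabilised ylide 14, which adds to the α-silyloxy ketone and collapses through the oxaphosphetane to the tetrasubstituted C1=C2 bond. The closest known reaction type is the cyclopentene annulation of stabilised enolates with 1-(alkoxycarbonyl)cyclopropylphosphonium salts (ring opening followed by intramolecular Wittig reaction). The five-membered ring is closed in the Wittig stage in a 5-exo-trig sense, the carbonyl oxygen staying outside the new ring. No stereocentre is created: C3 is the untouched C2 of the cyclopropane and keeps its configuration, while the stereocentre at the phosphorus-bearing carbon is destroyed. The step needs methyl-side enolate regiochemistry, which kinetic deprotonation at −78 °C next to the bulky silyloxymethyl group should secure, and attack at CH2 instead of the substituted ring carbon, which the branched substituent on the latter should secure. Fluoride added at the end removes the silyl group and the freed alkoxide lactonises onto the neighbouring ester to give 16.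

Step 8
Reactants: 16 (6R)-6-[(2S,5E)-1,1-dimethoxy-6,10-dimethylundeca-5,9-dien-2-yl]-3,4,5,6-tetrahydro-1H-cyclopenta[c]furan-1-one
Product: 17 [(3R)-3-[(2S,5E)-1,1-dimethoxy-6,10-dimethylundeca-5,9-dien-2-yl]cyclopent-1-ene-1,2-diyl]dimethanol
Conditions: iBu2AlH (4 equiv), CH2Cl2, −78 → 0 °C; aq. KNaC4H4O6 work-up
Reagents that add atoms: none
Why: 1,2-Reduction of the unsaturated lactone by the aluminium hydride (through the lactol) should give the 2-ene-1,4-diol without conjugate reduction or attack on the acetal.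

Step 9
Reactants: 17 [(3R)-3-[(2S,5E)-1,1-dimethoxy-6,10-dimethylundeca-5,9-dien-2-yl]cyclopent-1-ene-1,2-diyl]dimethanol
Product: 18 [(3R)-3-[(2S,5E)-1,1-dimethoxy-6,10-dimethylundeca-5,9-dien-2-yl]-2-(hydroxymethyl)cyclopent-1-en-1-yl]methyl acetate
Conditions: Candida antarctica lipase B (immobilised), vinyl acetate, tert-butyl methyl ether, 23 °C
Reagents that add atoms: vinyl acetate, CC(=O)OC=C
Why: Lipase-catalysed irreversible transesterification should acetylate the less hindered primary allylic hydroxyl on the C1 side, remote from the branched C3 substituent that shields the other hydroxymethyl group.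

Step 10
Reactants: 18 [(3R)-3-[(2S,5E)-1,1-dimethoxy-6,10-dimethylundeca-5,9-dien-2-yl]-2-(hydroxymethyl)cyclopent-1-en-1-yl]methyl acetate
Product: 19 [(3R)-3-[(2S,5E)-1,1-dimethoxy-6,10-dimethylundeca-5,9-dien-2-yl]-2-formylcyclopent-1-en-1-yl]methyl acetate
Conditions: MnO2 (excess), CH2Cl2, 23 °C
Reagents that add atoms: none
Why: MnO2 oxidises allylic alcohols selectively to enals under neutral conditions that preserve the acetate, the acetal and the isolated alkenes.

Step 11
Reactants: 19 [(3R)-3-[(2S,5E)-1,1-dimethoxy-6,10-dimethylundeca-5,9-dien-2-yl]-2-formylcyclopent-1-en-1-yl]methyl acetate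
Product: 20 [(3R)-2-formyl-3-[(2S,5E)-6,10-dimethyl-1-oxoundeca-5,9-dien-2-yl]cyclopent-1-en-1-yl]methyl acetate
Conditions: pyridinium p-toluenesulfonate (cat.), acetone/H2O (10:1), 35 °C
Reagents that add atoms: water, O
Why: Mild acid-catalysed hydrolysis of the acyclic dimethyl acetal releases the α-branched aldehyde under conditions too weak to epimerise it or to cleave the allylic acetate.

**Compound list**

1 | geranyl bromide, (2E)-1-bromo-3,7-dimethylocta-2,6-diene | BrC/C=C(\C)CCC=C(C)C | starting material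
2 | [2-(1,3-dioxan-2-yl)ethyl]magnesium bromide | Br[Mg]CCC1OCCCO1 | starting material
3 | 2-[(4E)-5,9-dimethyldeca-4,8-dien-1-yl]-1,3-dioxane | C1COC(CCC/C=C(\C)CCC=C(C)C)OC1 | intermediate
4 | (5E)-6,10-dimethylundeca-5,9-dienal | O=CCCC/C=C(\C)CCC=C(C)C | intermediate
5 | 2-[(triisopropylsilyl)oxy]acetaldehyde | O=CCO[Si](C(C)C)(C(C)C)C(C)C | starting material
6 | (2S,3R)-2-[(3E)-4,8-dimethylnona-3,7-dien-1-yl]-3-hydroxy-4-[(triisopropylsilyl)oxy]butanal (not isolated) | O=C[C@@H](CC/C=C(\C)CCC=C(C)C)[C@@H](O)CO[Si](C(C)C)(C(C)C)C(C)C | intermediate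
7 | (2R,3S,6E)-3-(dimethoxymethyl)-7,11-dimethyl-1-[(triisopropylsilyl)oxy]dodeca-6,10-dien-2-ol | COC(OC)[C@@H](CC/C=C(\C)CCC=C(C)C)[C@@H](O)CO[Si](C(C)C)(C(C)C)C(C)C | intermediate
8 | (2R,3S,6E)-3-(dimethoxymethyl)-7,11-dimethyldodeca-6,10-diene-1,2-diol | COC(OC)[C@@H](CC/C=C(\C)CCC=C(C)C)[C@@H](O)CO | intermediate
9 | (4R)-4-[(2S,5E)-1,1-dimethoxy-6,10-dimethylundeca-5,9-dien-2-yl]-1,3,2-dioxathiolane 2,2-dioxide | COC(OC)[C@@H](CC/C=C(\C)CCC=C(C)C)[C@@H]1COS(=O)(=O)O1 | intermediate
10 | ethyl (triphenyl-λ5-phosphanylidene)acetate | CCOC(=O)C=P(c1ccccc1)(c1ccccc1)c1ccccc1 | starting material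
11 | [(1S,2R)-2-[(2S,5E)-1,1-dimethoxy-6,10-dimethylundeca-5,9-dien-2-yl]-1-(ethoxycarbonyl)cyclopropyl]triphenylphosphonium tetrafluoroborate | COC(OC)[C@@H](CC/C=C(\C)CCC=C(C)C)[C@H]1C[C@]1(C(=O)OCC)[P+](c1ccccc1)(c1ccccc1)c1ccccc1.F[B-](F)(F)F | intermediate
12 | 1-[(tert-butyldimethylsilyl)oxy]propan-2-one | CC(=O)CO[Si](C)(C)C(C)(C)C | starting material
13 | lithium 3-[(tert-butyldimethylsilyl)oxy]prop-1-en-2-olate (not isolated) | [Li+].C=C([O-])CO[Si](C)(C)C(C)(C)C | intermediate
14 | ethyl (3R,4S,7E)-3-{4-[(tert-butyldimethylsilyl)oxy]-3-oxobutyl}-4-(dimethoxymethyl)-8,12-dimethyl-2-(triphenyl-λ5-phosphanylidene)trideca-7,11-dienoate (not isolated) | CCOC(=O)C(=P(c1ccccc1)(c1ccccc1)c1ccccc1)[C@@H]([C@@H](C(OC)OC)CC/C=C(\C)CCC=C(C)C)CCC(=O)CO[Si](C)(C)C(C)(C)C | intermediate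
15 | ethyl (5R)-2-{[(tert-butyldimethylsilyl)oxy]methyl}-5-[(2S,5E)-1,1-dimethoxy-6,10-dimethylundeca-5,9-dien-2-yl]cyclopent-1-ene-1-carboxylate (not isolated) | CC(C)(C)[Si](C)(C)OCC1=C(C(=O)OCC)[C@@H]([C@@H](C(OC)OC)CC/C=C(\C)CCC=C(C)C)CC1 | intermediate
16 | (6R)-6-[(2S,5E)-1,1-dimethoxy-6,10-dimethylundeca-5,9-dien-2-yl]-3,4,5,6-tetrahydro-1H-cyclopenta[c]furan-1-one | O=C1OCC2=C1[C@@H]([C@@H](C(OC)OC)CC/C=C(\C)CCC=C(C)C)CC2 | intermediate
17 | [(3R)-3-[(2S,5E)-1,1-dimethoxy-6,10-dimethylundeca-5,9-dien-2-yl]cyclopent-1-ene-1,2-diyl]dimethanol | OCC1=C(CO)[C@@H]([C@@H](C(OC)OC)CC/C=C(\C)CCC=C(C)C)CC1 | intermediate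
18 | [(3R)-3-[(2S,5E)-1,1-dimethoxy-6,10-dimethylundeca-5,9-dien-2-yl]-2-(hydroxymethyl)cyclopent-1-en-1-yl]methyl acetate | CC(=O)OCC1=C(CO)[C@@H]([C@@H](C(OC)OC)CC/C=C(\C)CCC=C(C)C)CC1 | intermediate
19 | [(3R)-3-[(2S,5E)-1,1-dimethoxy-6,10-dimethylundeca-5,9-dien-2-yl]-2-formylcyclopent-1-en-1-yl]methyl acetate | CC(=O)OCC1=C(C=O)[C@@H]([C@@H](C(OC)OC)CC/C=C(\C)CCC=C(C)C)CC1 | intermediate
20 | [(3R)-2-formyl-3-[(2S,5E)-6,10-dimethyl-1-oxoundeca-5,9-dien-2-yl]cyclopent-1-en-1-yl]methyl acetate | CC(=O)OCC1=C(C=O)[C@@H]([C@@H](C=O)CC/C=C(\C)CCC=C(C)C)CC1 | target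

Total step count: 11. Longest linear sequence: 11 steps (1 → 20).

**Steps most likely to fail**

1. Step 6 (labelled step). What may go wrong: slow ring closure of the weakly nucleophilic ylide at the hindered secondary carbon, or O-alkylation of the ylide in place of C-alkylation. Fallback with known chemistry, setting out from 9 and coming back at 15: cyclopropanation of 9 with the sodium salt of triethyl phosphonoacetate (NaH, 1,2-dimethoxyethane, reflux; primary alkylation, then 3-exo-tet closure with inversion) should give ethyl (1S,2R)-1-(diethoxyphosphoryl)-2-[(2S,5E)-1,1-dimethoxy-6,10-dimethylundeca-5,9-dien-2-yl]cyclopropane-1-carboxylate F1. Homoconjugate opening of F1 by the sodium enolate of prop-2-en-1-yl 4-[(tert-butyldimethylsilyl)oxy]-3-oxobutanoate F2 (made by crossed Claisen condensation of the lithium enolate of allyl acetate with methyl [(tert-butyldimethylsilyl)oxy]acetate) in dimethyl sulfoxide at 80 °C, followed in the same flask by intramolecular Horner–Wadsworth–Emmons olefination, should give 1-ethyl 3-prop-2-en-1-yl (5R)-2-{[(tert-butyldimethylsilyl)oxy]methyl}-5-[(2S,5E)-1,1-dimethoxy-6,10-dimethylundeca-5,9-dien-2-yl]cyclopent-1-ene-1,3-dicarboxylate F3. Deallylation with Pd(PPh3)4 and morpholine, thermal decarboxylation and re-conjugation with DBU return the route at 15, which is desilylated and lactonised to 16 as in step 7.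

2. Step 7. What may go wrong: proton transfer between the enolate and the ring-opened ketone, or loss of the methyl-side enolate regiochemistry on warming, leading to mixtures and double alkylation. Fallback, setting out from 12 and 11 and coming back at 14: condensation of 12 with N,N-dimethylhydrazine should give 1-[(tert-butyldimethylsilyl)oxy]propan-2-one N,N-dimethylhydrazone F4. Its lithium azaenolate (LiN(iPr)2, THF, −78 °C, deprotonation at the methyl group) opens 11 at the CH2 to give ethyl (3R,4S,7E)-3-{4-[(tert-butyldimethylsilyl)oxy]-3-(2,2-dimethylhydrazinylidene)butyl}-4-(dimethoxymethyl)-8,12-dimethyl-2-(triphenyl-λ5-phosphanylidene)trideca-7,11-dienoate F5. Buffered aqueous CuCl2 cleaves the hydrazone and returns the route at keto ylide 14, which is heated to close the ring and then treated with Bu4NF as in step 7.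

3. Step 9. What may go wrong: poor site selectivity between the two primary allylic hydroxyl groups, or acetyl migration. Fallback, setting out from 15 (isolated by leaving out the fluoride treatment in step 7) and coming back at 18: iBu2AlH reduction of the ester should give [(5R)-2-{[(tert-butyldimethylsilyl)oxy]methyl}-5-[(2S,5E)-1,1-dimethoxy-6,10-dimethylundeca-5,9-dien-2-yl]cyclopent-1-en-1-yl]methanol F6. NaH and 4-methoxybenzyl chloride give tert-butyl{[(3R)-3-[(2S,5E)-1,1-dimethoxy-6,10-dimethylundeca-5,9-dien-2-yl]-2-{[(4-methoxybenzyl)oxy]methyl}cyclopent-1-en-1-yl]methoxy}dimethylsilane F7. Bu4NF gives [(3R)-3-[(2S,5E)-1,1-dimethoxy-6,10-dimethylundeca-5,9-dien-2-yl]-2-{[(4-methoxybenzyl)oxy]methyl}cyclopent-1-en-1-yl]methanol F8. Acetic anhydride and pyridine give [(3R)-3-[(2S,5E)-1,1-dimethoxy-6,10-dimethylundeca-5,9-dien-2-yl]-2-{[(4-methoxybenzyl)oxy]methyl}cyclopent-1-en-1-yl]methyl acetate F9. DDQ in CH2Cl2/pH 7 buffer removes the 4-methoxybenzyl group and returns the route at 18.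

Further compounds
F1 | step 6 | ethyl (1S,2R)-1-(diethoxyphosphoryl)-2-[(2S,5E)-1,1-dimethoxy-6,10-dimethylundeca-5,9-dien-2-yl]cyclopropane-1-carboxylate | COC(OC)[C@@H](CC/C=C(\C)CCC=C(C)C)[C@H]1C[C@]1(C(=O)OCC)P(=O)(OCC)OCC
F2 | step 6 | prop-2-en-1-yl 4-[(tert-butyldimethylsilyl)oxy]-3-oxobutanoate | C=CCOC(=O)CC(=O)CO[Si](C)(C)C(C)(C)C
F3 | step 6 | 1-ethyl 3-prop-2-en-1-yl (5R)-2-{[(tert-butyldimethylsilyl)oxy]methyl}-5-[(2S,5E)-1,1-dimethoxy-6,10-dimethylundeca-5,9-dien-2-yl]cyclopent-1-ene-1,3-dicarboxylate | CC(C)(C)[Si](C)(C)OCC1=C(C(=O)OCC)[C@@H]([C@@H](C(OC)OC)CC/C=C(\C)CCC=C(C)C)CC1C(=O)OCC=C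
F4 | step 7 | 1-[(tert-butyldimethylsilyl)oxy]propan-2-one N,N-dimethylhydrazone | CC(=NN(C)C)CO[Si](C)(C)C(C)(C)C
F5 | step 7 | ethyl (3R,4S,7E)-3-{4-[(tert-butyldimethylsilyl)oxy]-3-(2,2-dimethylhydrazinylidene)butyl}-4-(dimethoxymethyl)-8,12-dimethyl-2-(triphenyl-λ5-phosphanylidene)trideca-7,11-dienoate | CCOC(=O)C(=P(c1ccccc1)(c1ccccc1)c1ccccc1)[C@@H]([C@@H](C(OC)OC)CC/C=C(\C)CCC=C(C)C)CCC(=NN(C)C)CO[Si](C)(C)C(C)(C)C
F6 | step 9 | [(5R)-2-{[(tert-butyldimethylsilyl)oxy]methyl}-5-[(2S,5E)-1,1-dimethoxy-6,10-dimethylundeca-5,9-dien-2-yl]cyclopent-1-en-1-yl]methanol | CC(C)(C)[Si](C)(C)OCC1=C(CO)[C@@H]([C@@H](C(OC)OC)CC/C=C(\C)CCC=C(C)C)CC1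
F7 | step 9 | tert-butyl{[(3R)-3-[(2S,5E)-1,1-dimethoxy-6,10-dimethylundeca-5,9-dien-2-yl]-2-{[(4-methoxybenzyl)oxy]methyl}cyclopent-1-en-1-yl]methoxy}dimethylsilane | CC(C)(C)[Si](C)(C)OCC1=C(COCc2ccc(OC)cc2)[C@@H]([C@@H](C(OC)OC)CC/C=C(\C)CCC=C(C)C)CC1
F8 | step 9 | [(3R)-3-[(2S,5E)-1,1-dimethoxy-6,10-dimethylundeca-5,9-dien-2-yl]-2-{[(4-methoxybenzyl)oxy]methyl}cyclopent-1-en-1-yl]methanol | OCC1=C(COCc2ccc(OC)cc2)[C@@H]([C@@H](C(OC)OC)CC/C=C(\C)CCC=C(C)C)CC1
F9 | step 9 | [(3R)-3-[(2S,5E)-1,1-dimethoxy-6,10-dimethylundeca-5,9-dien-2-yl]-2-{[(4-methoxybenzyl)oxy]methyl}cyclopent-1-en-1-yl]methyl acetate | CC(=O)OCC1=C(COCc2ccc(OC)cc2)[C@@H]([C@@H](C(OC)OC)CC/C=C(\C)CCC=C(C)C)CC1
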